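## Retrosynthetic overview

1. Ester C–O bond: target ⇒ (R)-shikonin + 3-acetoxy-3-methylbutanoic acid (carbodiimide coupling at the side-chain hydroxyl). The acid comes from 3-hydroxy-3-methylbutanoic acid through its benzyl ester.
2. Naphthazarin unmasking: (R)-shikonin ⇒ the same carbinol with its four ring oxygens tied up as two peri methylene acetals, removed in one anodic oxidation.
3. Stereocentre: the carbinol ⇒ prochiral aryl ketone, reduced by a ketoreductase. The enzyme is the asymmetric catalyst and this is the only stereocentre.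
4. Aryl–acyl C–C bond: ketone ⇒ aryllithium from the monobrominated bis-acetal + Weinreb amide of 4-methylpent-3-enoic acid.
5. Rings: the naphthalene core is bought intact as naphthazarin. The only rings formed are the two protective 1,3-dioxine rings (both in step 2), opened again in step 7.

Assumption: the naphthazarin tautomers interconvert rapidly, so products are drawn as the tautomer of the target SMILES, and the ketoreductase is picked from a commercial panel of (R)-selective enzymes.

## Forward route

Step 1
Reactants: 1 naphthazarin (5,8-dihydroxynaphthalene-1,4-dione)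
Product: 3 5,8-dihydroxy-2,3-dihydronaphthalene-1,4-dione (leuconaphthazarin), via naphthalene-1,4,5,8-tetrol 2 (not isolated)
Conditions: SnCl2·2H2O, 4 mol/L aq HCl, reflux, 1 h; cool, filter under N2
Reagents that add atoms: none
Why: Quinone reduction by divalent tin gives hydroquinone 2, which ketonises in acid to the stable crystalline diketo tautomer 3 (keto–enol tautomerism), so the air-sensitive tetrol is never handled.

Step 2
Reactants: 3 5,8-dihydroxy-2,3-dihydronaphthalene-1,4-dione
Product: 4 1,8:4,5-bis(methylenedioxy)naphthalene (naphtho[1,8-de:4,5-d'e']bis[1,3]dioxine)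
Conditions: BrCH2Cl (3 equiv), Cs2CO3 (5 equiv), DMF, Ar, 70 °C, sealed flask
Reagents that add atoms: bromochloromethane, ClCBr
Why: Base re-enolises 3 to the tetra-anion of tetrol 2 and a double Williamson etherification closes a six-membered 1,3-dioxine ring across each peri pair of oxygens, masking all four as acetals that tolerate organolithiums.

Step 3
Reactants: 4 1,8:4,5-bis(methylenedioxy)naphthalene
Product: 5 2-bromo-1,8:4,5-bis(methylenedioxy)naphthalene
Conditions: N-bromosuccinimide (1.0 equiv), MeCN, 0 °C → rt, dark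
Reagents that add atoms: N-bromosuccinimide, O=C1CCC(=O)N1Br
Why: Electrophilic aromatic bromination of the very electron-rich arene; the four ring CH positions of 4 are equivalent, so one equivalent gives a single monobromide.

Step 4
Reactants: 6 4-methylpent-3-enoic acid
Product: 8 N-methoxy-N,4-dimethylpent-3-enamide, via acyl imidazolide 7 (not isolated)
Conditions: 1,1'-carbonyldiimidazole (1.1 equiv), CH2Cl2, 0 °C → rt; then MeNHOMe·HCl (1.2 equiv), rt
Reagents that add atoms: N,O-dimethylhydroxylamine hydrochloride, CNOC.Cl; 1,1'-carbonyldiimidazole, O=C(n1ccnc1)n1ccnc1 (its imidazolyl group is carried only by 7)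
Why: Weinreb amide synthesis through an acyl imidazolide, which needs neither acid chloride nor strong base, so the β,γ-double bond does not move into conjugation.

Step 5
Reactants: 5 2-bromo-1,8:4,5-bis(methylenedioxy)naphthalene; 8 N-methoxy-N,4-dimethylpent-3-enamide
Product: 11 1-[1,8:4,5-bis(methylenedioxy)naphthalen-2-yl]-4-methylpent-3-en-1-one, via aryllithium 9 (not isolated), via lithium hemiaminal alkoxide 10 (not isolated)
Conditions: n-BuLi (1.05 equiv), THF, −78 °C, 20 min; then 8 (1.2 equiv), −78 °C, 1 h; AcOH in THF at −78 °C, then rt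
Reagents that add atoms: n-butyllithium, [Li]CCCC (lithium is carried only by 9 and 10)
Why: Bromine–lithium exchange followed by Weinreb ketone synthesis; the chelated adduct 10 survives until the cold acetic acid quench, which prevents over-addition and base-induced shift of the alkene into conjugation.

Step 6
Reactants: 11 1-[1,8:4,5-bis(methylenedioxy)naphthalen-2-yl]-4-methylpent-3-en-1-one
Product: 12 (1R)-1-[1,8:4,5-bis(methylenedioxy)naphthalen-2-yl]-4-methylpent-3-en-1-ol
Conditions: ketoreductase ((R)-selective, NADPH-dependent, anti-Prelog type), NADP+ (cat.), iPrOH (15% v/v), DMSO (10% v/v), KH2PO4/K2HPO4 buffer pH 7.0, MgSO4 (2 mmol/L), 30 °C; ee checked by chiral HPLC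
Reagents that add atoms: none
Why: Ketoreductase-catalysed asymmetric reduction in which the enzyme binds the flat aryl group in its large pocket and NADPH delivers hydride to the Si face of the carbonyl, creating the R carbinol centre, while isopropanol regenerates NADPH.

Step 7
Reactants: 12 (1R)-1-[1,8:4,5-bis(methylenedioxy)naphthalen-2-yl]-4-methylpent-3-en-1-ol
Product: 13 (R)-shikonin [5,8-dihydroxy-2-[(1R)-1-hydroxy-4-methylpent-3-en-1-yl]naphthalene-1,4-dione]
Conditions: constant-current electrolysis, undivided cell, graphite anode, Pt cathode, LiClO4 (0.1 mol/L), MeCN–H2O 1:1, rt, Ar, dark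
Reagents that add atoms: water, O
Why: Anodic oxidative deprotection: the electron-rich arene is oxidised well below the potential of the trisubstituted alkene, water attacks the oxidised ring and both methylene bridges leave as formaldehyde, giving the naphthazarin directly without touching the carbinol centre.

Step 8
Reactants: 14 3-hydroxy-3-methylbutanoic acid
Product: 15 benzyl 3-hydroxy-3-methylbutanoate
Conditions: BnBr (1.05 equiv), K2CO3 (1.2 equiv), DMF, rt
Reagents that add atoms: benzyl bromide, BrCc1ccccc1
Why: SN2 O-alkylation of the carboxylate; the tertiary alcohol is not deprotonated by K2CO3 and stays free.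

Step 9
Reactants: 15 benzyl 3-hydroxy-3-methylbutanoate
Product: 16 benzyl 3-acetoxy-3-methylbutanoate
Conditions: Ac2O (3 equiv), Et3N (4 equiv), DMAP (0.3 equiv), CH2Cl2, rt, 24–48 h
Reagents that add atoms: acetic anhydride, CC(=O)OC(C)=O
Why: DMAP-catalysed (Steglich-type) acetylation of the tertiary alcohol, run on the benzyl ester so that no mixed anhydride of the acid can form.

Step 10
Reactants: 16 benzyl 3-acetoxy-3-methylbutanoate
Product: 17 3-acetoxy-3-methylbutanoic acid
Conditions: H2 (1 atm), Pd/C (palladium on carbon, 10 wt% Pd), EtOAc, rt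
Reagents that add atoms: none
Why: Neutral hydrogenolysis of the benzyl ester leaves the tertiary acetate intact and gives only toluene as co-product.

Step 11
Reactants: 13 (R)-shikonin; 17 3-acetoxy-3-methylbutanoic acid
Product: 19 (1R)-1-(5,8-dihydroxy-1,4-dioxo-1,4-dihydronaphthalen-2-yl)-4-methylpent-3-en-1-yl 3-acetoxy-3-methylbutanoate (β-acetoxyisovalerylshikonin), via O-acylisourea 18 (not isolated)
Conditions: 17 (1.5 equiv), N,N'-dicyclohexylcarbodiimide (1.5 equiv), DMAP (0.2 equiv), CH2Cl2, 0 °C → rt, Ar, dark
Reagents that add atoms: N,N'-dicyclohexylcarbodiimide, C(=NC1CCCCC1)=NC1CCCCC1 (its atoms are carried only by 18)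
Why: Steglich esterification in which the side-chain secondary alcohol is the only nucleophilic hydroxyl, because both phenols are hydrogen-bonded to the peri quinone carbonyls, and acylation at oxygen leaves the R centre unchanged.

## Compound list

1 | naphthazarin (5,8-dihydroxynaphthalene-1,4-dione) | O=C1C=CC(=O)c2c(O)ccc(O)c12 | starting material
2 | naphthalene-1,4,5,8-tetrol | Oc1ccc(O)c2c(O)ccc(O)c12 | intermediate
3 | 5,8-dihydroxy-2,3-dihydronaphthalene-1,4-dione (leuconaphthazarin) | O=C1CCC(=O)c2c(O)ccc(O)c12 | intermediate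
4 | 1,8:4,5-bis(methylenedioxy)naphthalene (naphtho[1,8-de:4,5-d'e']bis[1,3]dioxine) | c1cc2OCOc3ccc4OCOc1c4c32 | intermediate
5 | 2-bromo-1,8:4,5-bis(methylenedioxy)naphthalene | Brc1cc2OCOc3ccc4OCOc1c4c32 | intermediate
6 | 4-methylpent-3-enoic acid | CC(C)=CCC(=O)O | starting material
7 | 1-(4-methylpent-3-enoyl)imidazole | CC(C)=CCC(=O)n1ccnc1 | intermediate
8 | N-methoxy-N,4-dimethylpent-3-enamide | CC(C)=CCC(=O)N(C)OC | intermediate
9 | [1,8:4,5-bis(methylenedioxy)naphthalen-2-yl]lithium | [Li]c1cc2OCOc3ccc4OCOc1c4c32 | intermediate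
10 | lithium 1-[1,8:4,5-bis(methylenedioxy)naphthalen-2-yl]-1-[methoxy(methyl)amino]-4-methylpent-3-en-1-olate (racemic; the centre is lost on collapse) | CC(C)=CCC([O-])(N(C)OC)c1cc2OCOc3ccc4OCOc1c4c32.[Li+] | intermediate
11 | 1-[1,8:4,5-bis(methylenedioxy)naphthalen-2-yl]-4-methylpent-3-en-1-one | CC(C)=CCC(=O)c1cc2OCOc3ccc4OCOc1c4c32 | intermediate
12 | (1R)-1-[1,8:4,5-bis(methylenedioxy)naphthalen-2-yl]-4-methylpent-3-en-1-ol | O[C@H](CC=C(C)C)c1cc2OCOc3ccc4OCOc1c4c32 | intermediate
13 | (R)-shikonin, 5,8-dihydroxy-2-[(1R)-1-hydroxy-4-methylpent-3-en-1-yl]naphthalene-1,4-dione | O[C@H](CC=C(C)C)C1=CC(=O)c2c(O)ccc(O)c2C1=O | intermediate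
14 | 3-hydroxy-3-methylbutanoic acid | CC(C)(O)CC(=O)O | starting material
15 | benzyl 3-hydroxy-3-methylbutanoate | CC(C)(O)CC(=O)OCc1ccccc1 | intermediate
16 | benzyl 3-acetoxy-3-methylbutanoate | CC(=O)OC(C)(C)CC(=O)OCc1ccccc1 | intermediate
17 | 3-acetoxy-3-methylbutanoic acid | CC(=O)OC(C)(C)CC(=O)O | intermediate
18 | O-(3-acetoxy-3-methylbutanoyl)-N,N'-dicyclohexylisourea | CC(=O)OC(C)(C)CC(=O)OC(=NC1CCCCC1)NC1CCCCC1 | intermediate
19 | (1R)-1-(5,8-dihydroxy-1,4-dioxo-1,4-dihydronaphthalen-2-yl)-4-methylpent-3-en-1-yl 3-acetoxy-3-methylbutanoate | CC(=O)OC(C)(C)CC(=O)O[C@H](CC=C(C)C)C1=CC(=O)c2c(O)ccc(O)c2C1=O | target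

## Step count and weak points

Total steps: 11. Longest linear sequence: 7 steps (1, 2, 3, 5, 6, 7, 11) from naphthazarin. Steps 4 and 8–10 are side branches.

**Step 6 (ketoreductase reduction).** Ketone 11 has two bulky substituents, so no panel enzyme may combine useful rate with high R selectivity. The fallback sets out from bromide 5 and comes back at alcohol 12. Bromide 5 is lithiated as in step 5 (n-BuLi, THF, −78 °C, through aryllithium 9) and formylated with DMF to give 1,8:4,5-bis(methylenedioxy)naphthalene-2-carbaldehyde F1. A Keck allylation (allyltributylstannane, Ti(OiPr)4 and (R)-BINOL as catalyst, 4 Å sieves, CH2Cl2, −20 °C) adds allyl to the Re face, in the sense this ligand enantiomer shows with benzaldehyde, and gives (1R)-1-[1,8:4,5-bis(methylenedioxy)naphthalen-2-yl]but-3-en-1-ol F2. Cross-metathesis of F2 with excess 2-methyl-2-butene (second-generation Grubbs catalyst, CH2Cl2, 40 °C) turns the vinyl end into the isopropylidene group and delivers 12.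

**Step 7 (anodic unmasking).** The free benzylic alcohol may be over-oxidised or fragment at the electrode, and shikonin is sensitive to light and acid. The fallback sets out from alcohol 12 and comes back at shikonin 13. Alcohol 12 is acetylated (Ac2O, pyridine, DMAP, CH2Cl2) to (1R)-1-[1,8:4,5-bis(methylenedioxy)naphthalen-2-yl]-4-methylpent-3-en-1-yl acetate F3. A chemical oxidant, (NH4)2Ce(NO3)6 (2.5 equiv) in MeCN–H2O at 0 °C, then unmasks the ring to give 1'-O-acetylshikonin F4. Brief hydrolysis (1 mol/L aq NaOH, N2, 0 °C, then dilute HCl) gives 13.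

**Step 11 (final esterification).** The side-chain alcohol of shikonin is hindered and weakly nucleophilic, the quinone is sensitive to DMAP and base, and the activated β-acetoxy acid can lose acetate. The fallback sets out from alcohol 12 and acid 17 and comes back at target 19. The ester is made before the quinone exists: coupling of 12 with 17 (N,N'-dicyclohexylcarbodiimide, DMAP, CH2Cl2) gives (1R)-1-[1,8:4,5-bis(methylenedioxy)naphthalen-2-yl]-4-methylpent-3-en-1-yl 3-acetoxy-3-methylbutanoate F5. The electrolysis of step 7 applied to F5 then releases 19 directly.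

Further compounds

F1 | step 6 | 1,8:4,5-bis(methylenedioxy)naphthalene-2-carbaldehyde | O=Cc1cc2OCOc3ccc4OCOc1c4c32
F2 | step 6 | (1R)-1-[1,8:4,5-bis(methylenedioxy)naphthalen-2-yl]but-3-en-1-ol | O[C@H](CC=C)c1cc2OCOc3ccc4OCOc1c4c32
F3 | step 7 | (1R)-1-[1,8:4,5-bis(methylenedioxy)naphthalen-2-yl]-4-methylpent-3-en-1-yl acetate | CC(=O)O[C@H](CC=C(C)C)c1cc2OCOc3ccc4OCOc1c4c32
F4 | step 7 | 1'-O-acetylshikonin, (1R)-1-(5,8-dihydroxy-1,4-dioxo-1,4-dihydronaphthalen-2-yl)-4-methylpent-3-en-1-yl acetate | CC(=O)O[C@H](CC=C(C)C)C1=CC(=O)c2c(O)ccc(O)c2C1=O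
F5 | step 11 | (1R)-1-[1,8:4,5-bis(methylenedioxy)naphthalen-2-yl]-4-methylpent-3-en-1-yl 3-acetoxy-3-methylbutanoate | CC(=O)OC(C)(C)CC(=O)O[C@H](CC=C(C)C)c1cc2OCOc3ccc4OCOc1c4c32
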